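The earlier runs and the new flask stem from a simulated flask from invented constants; the scatter is artificial.

I found it impossible to lay a straight line from the origin through the ochre run: from 6.00 min to 30.0 min the time grew 5.00-fold, but the readings of target grew 12.3-fold. The run opens with an induction period and then climbs steadily, so I reckoned with that later slope.

| flask | substrate | solid reagent | temperature | remark | time |
|---|---|---|---|---|---|
| green | 20 mM | 0.45 equiv | 40 °C | run made earlier |  |
| blue | 20 mM | 0.68 equiv | 73 °C | run made earlier |  |
| ochre | 30 mM | 0.90 equiv | 40 °C | run made earlier |  |
| ash | 20 mM | 0.900 equiv | 55 °C |  | 30 min |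
| birch | 20 mM | 0.900 equiv | 25 °C |  | 30 min |
| maple | 20 mM | 0.900 equiv | 85 °C |  | 30 min |

| run | time / min | target / % |
|---|---|---|
| green | 6.00 | 1.1 |
| green | 15.0 | 6.0 |
| green | 30.0 | 14.6 |
| green | 50.0 | 19.5 |
| blue | 2.50 | 1.3 |
| blue | 5.00 | 5.9 |
| blue | 8.00 | 9.2 |
| blue | 10.0 | 12.7 |
| ochre | 6.00 | 1.2 |
| ochre | 15.0 | 6.3 |
| ochre | 30.0 | 14.8 |
| ochre | 50.0 | 25.1 |

(each reading ± 0.5 percentage points)

- solid, in amounts per volume of the solution: solid reagent
- the earlier runs were read with a standard deviation of 0.5 percentage points
- on the list of suspects stand: substrate + partner -> target; substrate + partner -> isomer of the product; solid reagent <-> partner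
- at the start none of the solid reagent is in solution

* the best flask by amount of target, in percent of the substrate charged; "all alike" if 1.5 percentage points covers them all (ash / birch / maple / all alike)
* amount of target at the end, in percent of the substrate charged, ash
* amount of target at the end, in percent of the substrate charged, birch
* amount of target at the end, in percent of the substrate charged, maple

Ochre at 40 °C climbed by 0.00567 /min of the charge between 15.0 min and 30.0 min, and blue at 73 °C by 0.0136 /min between 5.00 min and 10.0 min. I took the logarithm of these two read slopes as a straight line in temperature, read off the slope at each flask's temperature and multiplied it by that flask's time, which gave one pure number, 25.3% for ash. This slope number is the share of the charge that a steady rise of target covers in the time allowed. Birch came to 11.4% and maple to 56.1%, so I expected maple to lead. Both lay outside the span from 40 °C to 73 °C, so I trusted them less.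

The number holds no concentration, and green and ochre, with different charges, agreed at 30.0 min: 14.6% against 14.8%. At 50.0 min their readings parted by 5.6 percentage points, against a scatter of 0.5 points, so one number did not cover these two runs at that time.

The forecast also chose maple, with 22% for ash, 6.5% for birch and 29% for maple, lower than my number for maple. It warned: “Maple is the least certain, since selectivity at high temperature is unknown and may fall.”

The flasks gave 27.7% in ash, 6.93% in birch and 39.2% in maple, so maple led.

    substrate + partner → target (k = 0.00559 /M/s, Ea = 50.0 kJ/mol)
    substrate + partner → isomer of the product (k = 0.00134 /M/s, Ea = 72.0 kJ/mol)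
    solid reagent ⇌ partner, rate k3*(cs3 - [partner]) while solid is left; crystals form when [partner] > cs3 (solubility = 11.0 mM, k = 0.00169 /s)
    (constants at 25 °C)

Ash gave 27.7% against its slope number of 25.3%, but maple fell below its 56.1%. The conversion into isomer of the product may be called the main reason: the maple run without that step gives 69.8% instead of 39.2%. A flask like ash kept at 70 °C has a slope number of 37.7%, and it gave 37.6%.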